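## Retrosynthetic overview

1. Target 16 ⇐ tri-O-benzyl isoflavone 15 ⇐ chalcone 13, by an oxidative 2→3 aryl shift and closure of the pyranone ring (ring C, formed last). Chalcone 13 ⇐ aldehyde 11 + acetophenone 12.
2. Key disconnection: the dihydrofuran ring of 11 (O1–C2–C3–C3a–C7a), whose C2 carries H, O1 and the exocyclic C(CH3)2OH, ⇐ the pyran ring of (3S)-2,2-dimethylchroman-3-ol 8. The ring oxygen shifts from CMe2 to the carbinol carbon: a six- to five-membered ring contraction with inversion, and water caps the CMe2 terminus.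
3. Chromanol 8 ⇐ chromene 4 (Jacobsen epoxidation, hydride opening at C4) ⇐ 2,4-dihydroxybenzaldehyde + prenal. The pyran annulation fixes the regiochemistry (ring O para to CHO, chelated OH left free), so no C-prenylation between two phenols and no 2′-OH/4′-OH ambiguity arise.
4. Ring order: both benzene rings are bought; pyran ring (step 1); contraction to the dihydrofuran (step 6); pyranone ring C (step 8).

Key step: step 6

Assumption: 1-[2,4-bis(benzyloxy)-6-hydroxyphenyl]ethan-1-one (12) is taken as a purchasable building block; chromane numbering (O1, C2–C4, C4a, C5–C8, C8a) and benzofuran numbering (O1, C2, C3, C3a, C4–C7, C7a) are used.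

## Route

Step 1
Reactants: 1 2,4-dihydroxybenzaldehyde; 2 3-methylbut-2-enal
Product: 4 5-hydroxy-2,2-dimethyl-2H-chromene-6-carbaldehyde, via quinone methide 3 (not isolated)
Conditions: pyridine, 140 °C, sealed tube
Reagents that add atoms: none
Why: Knoevenagel-type C-alkylation of the resorcinol at C3 (between the two hydroxyls), loss of water to ortho-quinone methide 3 and oxa-6π electrocyclisation should give the angular chromene, because the hydroxyl hydrogen-bonded to the formyl group stays out of the ring closure (chromene annulation of acyl resorcinols).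

Step 2
Reactants: 4 5-hydroxy-2,2-dimethyl-2H-chromene-6-carbaldehyde
Product: 5 5-(benzyloxy)-2,2-dimethyl-2H-chromene-6-carbaldehyde
Conditions: BnBr, K2CO3, DMF, 60 °C
Reagents that add atoms: benzyl bromide BrCc1ccccc1
Why: Williamson etherification of the chelated phenol in a dipolar aprotic solvent; the benzyl ether blocks the future 2′-OH during the oxidations and keeps it out of the later ring closures.

Step 3
Reactants: 5 5-(benzyloxy)-2,2-dimethyl-2H-chromene-6-carbaldehyde
Product: 6 5-(benzyloxy)-6-(dimethoxymethyl)-2,2-dimethyl-2H-chromene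
Conditions: HC(OMe)3, CSA (cat.), CH2Cl2, 23 °C; then Et3N
Reagents that add atoms: trimethyl orthoformate COC(OC)OC
Why: Acid-catalysed acetalisation with an orthoformate; the acetal shields the aldehyde from hypochlorite and hydride and removes the para-acceptor that would drain electron density from the ring oxygen needed in step 6.

Step 4
Reactants: 6 5-(benzyloxy)-6-(dimethoxymethyl)-2,2-dimethyl-2H-chromene
Product: 7 (3S,4S)-5-(benzyloxy)-6-(dimethoxymethyl)-3,4-epoxy-2,2-dimethylchromane
Conditions: (S,S)-Jacobsen Mn(salen)Cl (4 mol%), 4-phenylpyridine N-oxide, aq NaOCl (pH 11.3), CH2Cl2, 0 °C; crude product used directly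
Reagents that add atoms: sodium hypochlorite [Na+].[O-]Cl
Why: Jacobsen–Katsuki epoxidation, for which cis-aryl olefins of the 2,2-dimethylchromene class are privileged substrates; the (S,S)-salen manganese catalyst controls the face and should give the (3S,4S)-epoxide, by analogy with its known sense on indene.

Step 5
Reactants: 7 (3S,4S)-5-(benzyloxy)-6-(dimethoxymethyl)-3,4-epoxy-2,2-dimethylchromane
Product: 8 (3S)-5-(benzyloxy)-6-(dimethoxymethyl)-2,2-dimethylchroman-3-ol
Conditions: LiAlH4, THF, 0 °C
Reagents that add atoms: none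
Why: SN2 hydride opening of the epoxide at the activated benzylic C4, remote from the gem-dimethyl group, leaves the C3–O bond and its (S) configuration untouched (regioselective reductive epoxide opening); acetal and benzyl ether are inert to LiAlH4.

Step 6
Reactants: 8 (3S)-5-(benzyloxy)-6-(dimethoxymethyl)-2,2-dimethylchroman-3-ol
Product: 11 (2R)-4-(benzyloxy)-2-(2-hydroxypropan-2-yl)-2,3-dihydrobenzofuran-5-carbaldehyde, via chromanyl triflate 9 (not isolated), via ring-contracted acetal 10 (not isolated)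
Conditions: Tf2O (1.1 equiv), 2,6-lutidine, CH2Cl2, −78 °C; then THF–H2O 3:1, −78 → 23 °C; then 1 M HCl, 23 °C
Reagents that add atoms: water O (tertiary OH and aldehyde oxygen); trifluoromethanesulfonic anhydride O=S(=O)(OS(=O)(=O)C(F)(F)F)C(F)(F)F (its atoms stay only in intermediate 9)
Why: Triflation of the C3 carbinol sets up a stereospecific 1,2-shift of the ring oxygen: O1, anti-periplanar to the pseudo-equatorial C3–OTf bond, displaces triflate from the back to give an O-aryl oxiranium ion spanning C2 and C3, which opens at the tertiary carbon and is captured there by water as the C(CH3)2OH group. The closest known reaction type is the ring contraction of 3-activated 2,2-dimethylchroman-3-ols (sulfonate, DAST or Mitsunobu activation) to 2-isopropenyl- or 2-(2-fluoropropan-2-yl)-2,3-dihydrobenzofurans, and the deaminative contraction of 2-aminopyranoses to 2,5-anhydro sugars; here the cation is trapped by water instead of losing a proton. The dihydrofuran ring closes by 3-exo-tet attack of O1 on C3 followed by cleavage of the O1–CMe2 bond, a net 1,2-oxygen shift from a six- to a five-membered ring. The single stereocentre is controlled by the substrate: backside attack inverts C3, so (3S)-8 should give the (2R)-dihydrofuran, and no cation sits on the stereogenic carbon. The step needs oxygen migration to win over elimination or 1,2-hydride shift towards the chromene, over migration of a C2 methyl group and over proton loss from the tertiary cation; the gem-dimethyl terminus, the ring oxygen kept electron-rich by the acetal in place of a para-formyl group, the hindered non-nucleophilic base and ionisation in an aqueous medium at low temperature secure this. Acidification then unmasks the aldehyde without harming the β-aryloxy tertiary alcohol.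

Step 7
Reactants: 11 (2R)-4-(benzyloxy)-2-(2-hydroxypropan-2-yl)-2,3-dihydrobenzofuran-5-carbaldehyde; 12 1-[2,4-bis(benzyloxy)-6-hydroxyphenyl]ethan-1-one
Product: 13 (E)-1-[2,4-bis(benzyloxy)-6-hydroxyphenyl]-3-[(2R)-4-(benzyloxy)-2-(2-hydroxypropan-2-yl)-2,3-dihydrobenzofuran-5-yl]prop-2-en-1-one
Conditions: KOH (50% aq), EtOH, 23 °C
Reagents that add atoms: none
Why: Claisen–Schmidt condensation of the methyl ketone with the non-enolisable aldehyde, dehydration giving the (E)-enone; the C2 stereocentre carries no acidic hydrogen and is not at risk.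

Step 8
Reactants: 13 (E)-1-[2,4-bis(benzyloxy)-6-hydroxyphenyl]-3-[(2R)-4-(benzyloxy)-2-(2-hydroxypropan-2-yl)-2,3-dihydrobenzofuran-5-yl]prop-2-en-1-one
Product: 15 5,7-bis(benzyloxy)-3-[(2R)-4-(benzyloxy)-2-(2-hydroxypropan-2-yl)-2,3-dihydrobenzofuran-5-yl]-4H-chromen-4-one, via ketoacetal 14 (not isolated)
Conditions: Tl(NO3)3·3H2O (1.1 equiv), MeOH, 23 °C; then 2 M aq HCl, 40 °C
Reagents that add atoms: methanol CO (the two OMe groups of 14; lost again in the ring closure)
Why: Thallium(III)-mediated oxidative rearrangement of a 2′-hydroxychalcone: methoxythallation of the enone and 1,2-shift of the electron-rich aryl group (ortho- and para-oxygenated, hence a high migratory aptitude) from Cβ to Cα with loss of Tl(I) should give β-ketoacetal 14 as a mixture of epimers at a carbon that is planarised afterwards, and acid then closes the pyranone ring through the only free phenol and eliminates methanol (classical chalcone route to isoflavones).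

Step 9
Reactants: 15 5,7-bis(benzyloxy)-3-[(2R)-4-(benzyloxy)-2-(2-hydroxypropan-2-yl)-2,3-dihydrobenzofuran-5-yl]-4H-chromen-4-one
Product: 16 5,7-dihydroxy-3-[(2R)-4-hydroxy-2-(2-hydroxypropan-2-yl)-2,3-dihydrobenzofuran-5-yl]-4H-chromen-4-one
Conditions: H2 (1 atm), 10% Pd/C, EtOAc–MeOH, 23 °C, stopped at full debenzylation
Reagents that add atoms: none
Why: Hydrogenolysis of the three benzyl ethers over palladium under mild conditions that should leave the chromone C2=C3 bond, the aryl alkyl ether of the dihydrofuran and the tertiary alcohol intact; the stereocentre is not benzylic and is not affected.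

## Compound list

1 | 2,4-dihydroxybenzaldehyde | O=Cc1ccc(O)cc1O | starting material
2 | 3-methylbut-2-enal | CC(C)=CC=O | starting material
3 | 3-hydroxy-5-(3-methylbut-2-en-1-ylidene)-4-oxocyclohexa-2,6-diene... ortho-quinone methide of the condensation (2-hydroxy-3-(3-methylbut-2-enylidene)-4-oxocyclohexa-1,5-diene-1-carbaldehyde) | O=CC1=C(O)C(=CC=C(C)C)C(=O)C=C1 | intermediate (not isolated)
4 | 5-hydroxy-2,2-dimethyl-2H-chromene-6-carbaldehyde | CC1(C)C=Cc2c(O)c(C=O)ccc2O1 | intermediate
5 | 5-(benzyloxy)-2,2-dimethyl-2H-chromene-6-carbaldehyde | CC1(C)C=Cc2c(OCc3ccccc3)c(C=O)ccc2O1 | intermediate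
6 | 5-(benzyloxy)-6-(dimethoxymethyl)-2,2-dimethyl-2H-chromene | CC1(C)C=Cc2c(OCc3ccccc3)c(C(OC)OC)ccc2O1 | intermediate
7 | (3S,4S)-5-(benzyloxy)-6-(dimethoxymethyl)-3,4-epoxy-2,2-dimethylchromane | CC1(C)Oc2ccc(C(OC)OC)c(OCc4ccccc4)c2[C@@H]3O[C@H]13 | intermediate
8 | (3S)-5-(benzyloxy)-6-(dimethoxymethyl)-2,2-dimethylchroman-3-ol | CC1(C)Oc2ccc(C(OC)OC)c(OCc3ccccc3)c2C[C@@H]1O | intermediate
9 | (3S)-5-(benzyloxy)-6-(dimethoxymethyl)-2,2-dimethylchroman-3-yl trifluoromethanesulfonate | CC1(C)Oc2ccc(C(OC)OC)c(OCc3ccccc3)c2C[C@@H]1OS(=O)(=O)C(F)(F)F | intermediate (not isolated)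
10 | 2-[(2R)-4-(benzyloxy)-5-(dimethoxymethyl)-2,3-dihydrobenzofuran-2-yl]propan-2-ol | CC(C)(O)[C@H]1Cc2c(OCc3ccccc3)c(C(OC)OC)ccc2O1 | intermediate (not isolated)
11 | (2R)-4-(benzyloxy)-2-(2-hydroxypropan-2-yl)-2,3-dihydrobenzofuran-5-carbaldehyde | CC(C)(O)[C@H]1Cc2c(OCc3ccccc3)c(C=O)ccc2O1 | intermediate
12 | 1-[2,4-bis(benzyloxy)-6-hydroxyphenyl]ethan-1-one | CC(=O)c1c(O)cc(OCc2ccccc2)cc1OCc1ccccc1 | starting material
13 | (E)-1-[2,4-bis(benzyloxy)-6-hydroxyphenyl]-3-[(2R)-4-(benzyloxy)-2-(2-hydroxypropan-2-yl)-2,3-dihydrobenzofuran-5-yl]prop-2-en-1-one | CC(C)(O)[C@H]1Cc2c(OCc3ccccc3)c(/C=C/C(=O)c3c(O)cc(OCc4ccccc4)cc3OCc3ccccc3)ccc2O1 | intermediate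
14 | 1-[2,4-bis(benzyloxy)-6-hydroxyphenyl]-2-[(2R)-4-(benzyloxy)-2-(2-hydroxypropan-2-yl)-2,3-dihydrobenzofuran-5-yl]-3,3-dimethoxypropan-1-one (both epimers at C2 of the propanone) | CC(C)(O)[C@H]1Cc2c(OCc3ccccc3)c(C(C(OC)OC)C(=O)c3c(O)cc(OCc4ccccc4)cc3OCc3ccccc3)ccc2O1 | intermediate (not isolated)
15 | 5,7-bis(benzyloxy)-3-[(2R)-4-(benzyloxy)-2-(2-hydroxypropan-2-yl)-2,3-dihydrobenzofuran-5-yl]-4H-chromen-4-one | CC(C)(O)[C@H]1Cc2c(OCc3ccccc3)c(-c3coc4cc(OCc5ccccc5)cc(OCc5ccccc5)c4c3=O)ccc2O1 | intermediate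
16 | 5,7-dihydroxy-3-[(2R)-4-hydroxy-2-(2-hydroxypropan-2-yl)-2,3-dihydrobenzofuran-5-yl]-4H-chromen-4-one | CC(C)(O)[C@H]1Cc2c(ccc(-c3coc4cc(O)cc(O)c4c3=O)c2O)O1 | target

## Step count and risks

Total steps: 9. Longest linear sequence: 9 (steps 1–9 from 1; 12 enters at step 7).

**Step 6 (key step).** The C3 triflate may ionise along other channels: base-induced elimination or 1,2-hydride shift from C4 towards the chromene, migration of a C2 methyl group, or proton loss from the tertiary cation to the isopropenyl compound instead of capture by water. The fallback sets out from 1 and returns at 11; it closes the dihydrofuran in the conventional sense, by 5-exo opening of a prenyl epoxide. C-Prenylation of 1 at C3 (prenyl bromide, aq KOH) would give 2,4-dihydroxy-3-(3-methylbut-2-en-1-yl)benzaldehyde F1. Silylation (TBSCl, imidazole, DMF) would give 2,4-bis[(tert-butyldimethylsilyl)oxy]-3-(3-methylbut-2-en-1-yl)benzaldehyde F2. Shi epoxidation with the enantiomer of the fructose-derived ketone that delivers the (S)-epoxide (Oxone, K2CO3 buffer, MeCN–DMM–H2O, 0 °C) would give 2,4-bis[(tert-butyldimethylsilyl)oxy]-3-{[(2S)-3,3-dimethyloxiran-2-yl]methyl}benzaldehyde F3. TBAF in THF would free both phenols; the more acidic 4-phenoxide, not tied up in a hydrogen bond to the formyl group, should open the epoxide at its secondary carbon (5-exo-tet, inversion) to give (2R)-4-hydroxy-2-(2-hydroxypropan-2-yl)-2,3-dihydrobenzofuran-5-carbaldehyde F4. Benzylation as in step 2 would give 11.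

**Step 8.** Thallium(III) may divert the free 2′-hydroxychalcone into oxidative cyclisation (aurone formation) or over-oxidise the electron-rich dihydrobenzofuran ring, and the tertiary alcohol may undergo methanolysis in the acidic stage. The fallback sets out from 11 and 12 and returns at 15; it makes the C3–C1′ bond by cross-coupling instead of aryl migration. Dakin oxidation of 11 (mCPBA, CH2Cl2; then K2CO3, MeOH) would pass through (2R)-4-(benzyloxy)-2-(2-hydroxypropan-2-yl)-2,3-dihydrobenzofuran-5-yl formate F5 and give (2R)-4-(benzyloxy)-2-(2-hydroxypropan-2-yl)-2,3-dihydrobenzofuran-5-ol F6. PhNTf2 and Et3N would give (2R)-4-(benzyloxy)-2-(2-hydroxypropan-2-yl)-2,3-dihydrobenzofuran-5-yl trifluoromethanesulfonate F7. Miyaura borylation (B2pin2, PdCl2(dppf), KOAc, dioxane, 80 °C) would give 2-[(2R)-4-(benzyloxy)-5-(4,4,5,5-tetramethyl-1,3,2-dioxaborolan-2-yl)-2,3-dihydrobenzofuran-2-yl]propan-2-ol F8. In parallel, 12 with DMF dimethyl acetal (toluene, 90 °C) would give (E)-1-[2,4-bis(benzyloxy)-6-hydroxyphenyl]-3-(dimethylamino)prop-2-en-1-one F9, and iodine in MeOH would close it to 5,7-bis(benzyloxy)-3-iodo-4H-chromen-4-one F10. Suzuki–Miyaura coupling of F8 with F10 (PdCl2(dppf), K2CO3, DME–H2O, 80 °C) would give 15.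

**Step 4.** The benzylic epoxide, activated by two ortho oxygen substituents, may open solvolytically or rearrange (Meinwald type) before it is reduced, and the peri-benzyloxy group may lower the facial selectivity of the oxo transfer. The fallback sets out from 6 and returns at 8; it sets the C3 stereocentre by ketone reduction. Hydroboration–oxidation of 6 (BH3·THF, 0 °C; then NaOH, H2O2) should place boron at C3, remote from the aryl ring, and give racemic 5-(benzyloxy)-6-(dimethoxymethyl)-2,2-dimethylchroman-3-ol F11. Dess–Martin periodinane (NaHCO3, CH2Cl2) would give 5-(benzyloxy)-6-(dimethoxymethyl)-2,2-dimethylchroman-3-one F12. CBS reduction with the (R)-oxazaborolidine and BH3·SMe2, with the quaternary C2 as the large group, is expected to return (3S)-8.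

Further compounds
F1 | step 6 | 2,4-dihydroxy-3-(3-methylbut-2-en-1-yl)benzaldehyde | CC(C)=CCc1c(O)ccc(C=O)c1O
F2 | step 6 | 2,4-bis[(tert-butyldimethylsilyl)oxy]-3-(3-methylbut-2-en-1-yl)benzaldehyde | CC(C)=CCc1c(O[Si](C)(C)C(C)(C)C)ccc(C=O)c1O[Si](C)(C)C(C)(C)C
F3 | step 6 | 2,4-bis[(tert-butyldimethylsilyl)oxy]-3-{[(2S)-3,3-dimethyloxiran-2-yl]methyl}benzaldehyde | CC1(C)O[C@H]1Cc1c(O[Si](C)(C)C(C)(C)C)ccc(C=O)c1O[Si](C)(C)C(C)(C)C
F4 | step 6 | (2R)-4-hydroxy-2-(2-hydroxypropan-2-yl)-2,3-dihydrobenzofuran-5-carbaldehyde | CC(C)(O)[C@H]1Cc2c(O)c(C=O)ccc2O1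
F5 | step 8 | (2R)-4-(benzyloxy)-2-(2-hydroxypropan-2-yl)-2,3-dihydrobenzofuran-5-yl formate | CC(C)(O)[C@H]1Cc2c(OCc3ccccc3)c(OC=O)ccc2O1
F6 | step 8 | (2R)-4-(benzyloxy)-2-(2-hydroxypropan-2-yl)-2,3-dihydrobenzofuran-5-ol | CC(C)(O)[C@H]1Cc2c(OCc3ccccc3)c(O)ccc2O1
F7 | step 8 | (2R)-4-(benzyloxy)-2-(2-hydroxypropan-2-yl)-2,3-dihydrobenzofuran-5-yl trifluoromethanesulfonate | CC(C)(O)[C@H]1Cc2c(OCc3ccccc3)c(OS(=O)(=O)C(F)(F)F)ccc2O1
F8 | step 8 | 2-[(2R)-4-(benzyloxy)-5-(4,4,5,5-tetramethyl-1,3,2-dioxaborolan-2-yl)-2,3-dihydrobenzofuran-2-yl]propan-2-ol | CC(C)(O)[C@H]1Cc2c(OCc3ccccc3)c(B3OC(C)(C)C(C)(C)O3)ccc2O1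
F9 | step 8 | (E)-1-[2,4-bis(benzyloxy)-6-hydroxyphenyl]-3-(dimethylamino)prop-2-en-1-one | CN(C)/C=C/C(=O)c1c(O)cc(OCc2ccccc2)cc1OCc1ccccc1
F10 | step 8 | 5,7-bis(benzyloxy)-3-iodo-4H-chromen-4-one | O=c1c(I)coc2cc(OCc3ccccc3)cc(OCc3ccccc3)c12
F11 | step 4 | racemic 5-(benzyloxy)-6-(dimethoxymethyl)-2,2-dimethylchroman-3-ol | CC1(C)Oc2ccc(C(OC)OC)c(OCc3ccccc3)c2CC1O
F12 | step 4 | 5-(benzyloxy)-6-(dimethoxymethyl)-2,2-dimethylchroman-3-one | CC1(C)Oc2ccc(C(OC)OC)c(OCc3ccccc3)c2CC1=O
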